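Numbering follows carotenoid usage: ring C2–C3–C4–C5–C6, C2 carries the isopropenyl group C1(=C16)C17, C5 carries OH and methyl C18, the polyene starts at C7. The feature that allows the key step: C2 is allylic to the C1=C16 alkene and bonded to C6, and C6 lies between the oxygen-bearing C5 and C7, so C6 can act as a 1,3-dicarbonyl carbon and C2 as an allyl terminus of one open chain.
Retrosynthetic cuts, in order: C11=C12 (Wittig, C15 ring aldehyde + C25 ψ-end phosphonium salt), C7=C8 (Horner–Wadsworth–Emmons, C5 phosphonate), C5–C18 (methyl addition to the ring ketone), the ring bond C2–C6 (palladium allylic alkylation), C3–C4 (acetoacetate dianion alkylation); the C25 unit is cut at C11'=C12' into a pseudoionone-derived C15 salt and the C10 trienedial.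
Forward: an open-chain β-keto ester allyl carbonate is closed to the cyclopentanone, the only ring (step 6); C5 is methylated, C7 is taken to the aldehyde, and the chain grows C10 → C15 → C40, the silyl group coming off last.
Stereochemistry: C2 from the chiral palladium catalyst; C6 by equilibration of the keto ester to trans; C5 by methyl addition anti to the ester; the alkenes from the E allylic chloride, E-selective olefinations and thermal Z→E isomerisation.

Key step: step 6

Assumption (step 6): the (R,R) ligand is written on the basis of the usual working model for this ligand family; the sense of induction would be checked on the first run and the (S,S) ligand used if it proves opposite.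
Assumption (step 13): pseudoionone is used as the (3E,5E) isomer; any 5Z material is removed when salt 21 is crystallised.

Step 1
Reactants: 1 2-methyl-2-vinyloxirane (isoprene monoxide, racemic)
Product: 2 (2E)-4-chloro-2-methylbut-2-en-1-ol
Conditions: TiCl4, CH2Cl2, −90 → −78 °C; then H2O
Reagents that add atoms: titanium tetrachloride, Cl[Ti](Cl)(Cl)Cl
Why: Lewis-acid-activated SN2' opening of a vinyl epoxide, in which chloride adds to the vinyl terminus as the C–O bond breaks, should give the E trisubstituted chloro alcohol directly.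

Step 2
Reactants: 2 (2E)-4-chloro-2-methylbut-2-en-1-ol
Product: 3 tert-butyl{[(2E)-4-chloro-2-methylbut-2-en-1-yl]oxy}dimethylsilane
Conditions: TBSCl, imidazole, CH2Cl2, 0 °C → rt
Reagents that add atoms: tert-butyldimethylsilyl chloride, CC(C)(C)[Si](C)(C)Cl
Why: Routine silylation of a primary alcohol with a silyl chloride and imidazole leaves the allylic chloride alone and masks the hydroxyl against the dianion of step 3.

Step 3
Reactants: 4 methyl acetoacetate; 3 silyl ether of the chloro alcohol
Product: 6 methyl (6E)-8-[(tert-butyldimethylsilyl)oxy]-7-methyl-3-oxooct-6-enoate, via acetoacetate dianion 5 (not isolated)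
Conditions: 4, NaH, THF, 0 °C; n-BuLi, 0 °C; then 3, 0 °C → rt; AcOH quench
Reagents that add atoms: none
Why: Huckin–Weiler dianion alkylation, in which the terminal carbanion of the bis-enolate is the more nucleophilic carbon and displaces the primary allylic chloride by SN2, forms C3–C4 with the E alkene intact.

Step 4
Reactants: 6 silyl-protected keto ester
Product: 7 methyl (6E)-8-hydroxy-7-methyl-3-oxooct-6-enoate
Conditions: HF (48 % aq), MeCN, 0 °C
Reagents that add atoms: none
Why: Fluoride cleavage of a primary tert-butyldimethylsilyl ether proceeds under mildly acidic conditions that the β-keto ester and the trisubstituted alkene tolerate.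

Step 5
Reactants: 7 hydroxy keto ester
Product: 8 methyl (6E)-8-[(methoxycarbonyl)oxy]-7-methyl-3-oxooct-6-enoate
Conditions: ClCO2Me, pyridine, CH2Cl2, 0 °C
Reagents that add atoms: methyl chloroformate, COC(=O)Cl
Why: Chloroformate acylation of the primary allylic alcohol, faster than reaction at the enol, gives the allylic methyl carbonate, a leaving group that supplies its own base on ionisation.

Step 6
Reactants: 8 allylic carbonate of the β-keto ester
Product: 9 methyl (1R,5S)-2-oxo-5-(prop-1-en-2-yl)cyclopentane-1-carboxylate (trans)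
Conditions: Pd2(dba)3·CHCl3 (2.5 mol %), (1R,2R)-N,N'-bis[2-(diphenylphosphino)benzoyl]cyclohexane-1,2-diamine (7.5 mol %), CH2Cl2 (0.02 M, degassed), rt
Reagents that add atoms: none
Why: Zerovalent palladium carrying the chiral diphosphine ionises the allylic carbonate with inversion to a cationic 2-methylallyl complex, the expelled methyl carbonate loses CO2, and the methoxide so formed deprotonates the β-keto ester, whose soft enolate carbon C6 attacks the internal allyl terminus C2 on the face opposite the metal and leaves C1=C16 as the isopropenyl alkene. The closest known reaction type is the intramolecular Tsuji–Trost alkylation of 8-oxy-3-oxooct-6-enoates to 2-alkoxycarbonyl-3-vinylcyclopentanones, which has also been run with chiral diphosphines. The cyclopentanone closes in the 5-exo-trig mode with respect to the allyl unit. C2 is controlled by the ligand, which selects between the two diastereomeric allyl complexes that interconvert through the η1 form at the unsubstituted CH2 terminus, and C6 is controlled thermodynamically, equilibrating through the enol to the trans keto ester. The step needs carbon over oxygen alkylation and five- over seven-membered closure: the enol ether from oxygen attack is itself an allylic ether that re-ionises and drains to the ketone, and the allyl geometry formed from the E alkene holds C3 and C16 trans, so a seven-membered ring is out of reach without prior isomerisation, whereas the 5-exo closure needs none.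

Step 7
Reactants: 9 trans keto ester
Product: 10 methyl (1R,2S,5S)-2-hydroxy-2-methyl-5-(prop-1-en-2-yl)cyclopentane-1-carboxylate
Conditions: CeCl3 (anhydrous, 1.5 equiv), THF, rt, 1 h; then MeMgBr (1.5 equiv), −78 → −40 °C; H2O quench
Reagents that add atoms: methylmagnesium bromide, C[Mg]Br
Why: CeCl3-mediated Grignard addition to an enolisable 1,3-dicarbonyl compound, in which chelation by cerium activates the ketone and tames the basicity of the reagent so that 1,2-addition should outrun deprotonation, brings methyl to C5 from the face of H-6, anti to the ester, and so sets the (5S) carbinol with OH cis to the ester.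

Step 8
Reactants: 10 tertiary hydroxy ester
Product: 11 methyl (1R,2S,5S)-2-methyl-5-(prop-1-en-2-yl)-2-[(triethylsilyl)oxy]cyclopentane-1-carboxylate
Conditions: Et3SiOTf, 2,6-lutidine, CH2Cl2, −78 → 0 °C
Reagents that add atoms: triethylsilyl trifluoromethanesulfonate, CC[Si](CC)(CC)OS(=O)(=O)C(F)(F)F
Why: Silyl triflate silylation of a hindered tertiary alcohol gives an ether that blocks retro-aldol cleavage and β-elimination in the basic steps that follow.

Step 9
Reactants: 11 silyloxy ester
Product: 12 {(1S,2S,5S)-2-methyl-5-(prop-1-en-2-yl)-2-[(triethylsilyl)oxy]cyclopentyl}methanol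
Conditions: iBu2AlH (2.5 equiv), CH2Cl2, −78 → 0 °C; aq potassium sodium tartrate
Reagents that add atoms: none
Why: Hydride reduction of the ester to the primary alcohol with excess iBu2AlH leaves the silyl ether and the alkene untouched.

Step 10
Reactants: 12 primary alcohol
Product: 13 (1R,2S,5S)-2-methyl-5-(prop-1-en-2-yl)-2-[(triethylsilyl)oxy]cyclopentane-1-carbaldehyde
Conditions: Pr4N[RuO4] (5 mol %), N-methylmorpholine N-oxide, 4 Å MS, CH2Cl2, rt
Reagents that add atoms: none
Why: Ley–Griffith oxidation of the primary alcohol to the aldehyde runs under neutral conditions, so the α-stereocentre C6 and the β-silyloxy group should survive.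

Step 11
Reactants: 13 ring aldehyde; 14 diethyl [(2E)-3-cyano-2-methylprop-2-en-1-yl]phosphonate
Product: 16 (2E,4E)-3-methyl-5-{(1R,2S,5S)-2-methyl-5-(prop-1-en-2-yl)-2-[(triethylsilyl)oxy]cyclopentyl}penta-2,4-dienenitrile, via phosphonate carbanion 15 (not isolated)
Conditions: 14, NaH, THF, 0 °C; then 13, −78 °C → rt
Reagents that add atoms: none
Why: Horner–Wadsworth–Emmons olefination with a vinylogous cyanomethylphosphonate should give the E C7=C8 alkene, the C9=C10 geometry comes with the reagent (a minor 9Z isomer is removed by chromatography), and C6 already holds its more stable configuration, trans to both neighbouring carbon substituents.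

Step 12
Reactants: 16 dienenitrile
Product: 18 (2E,4E)-3-methyl-5-{(1R,2S,5S)-2-methyl-5-(prop-1-en-2-yl)-2-[(triethylsilyl)oxy]cyclopentyl}penta-2,4-dienal, via aluminium aldimine 17 (not isolated)
Conditions: iBu2AlH (1.2 equiv), toluene, −78 °C; then wet SiO2, 0 °C
Reagents that add atoms: water, O
Why: Partial reduction of a nitrile with iBu2AlH stops at the N-aluminated aldimine, which is hydrolysed on wet silica to the dienal without loss of the silyl ether.

Step 13
Reactants: 19 pseudoionone, (3E,5E)-6,10-dimethylundeca-3,5,9-trien-2-one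
Product: 20 (4E,6E)-3,7,11-trimethyldodeca-1,4,6,10-tetraen-3-ol (racemic)
Conditions: CH2=CHMgBr, THF, 0 °C; H2O quench
Reagents that add atoms: vinylmagnesium bromide, C=C[Mg]Br
Why: Grignard 1,2-addition of the vinyl reagent to the dienone carbonyl gives the tertiary bis-allylic alcohol, whose new centre is lost again in step 14.

Step 14
Reactants: 20 vinyl carbinol
Product: 21 [(2E,4E,6E)-3,7,11-trimethyldodeca-2,4,6,10-tetraen-1-yl]triphenylphosphonium bromide
Conditions: PPh3·HBr, MeOH, rt; crystallisation
Reagents that add atoms: triphenylphosphine hydrobromide, [Br-].[PH+](c1ccccc1)(c1ccccc1)c1ccccc1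
Why: Acid-promoted ionisation of the tertiary allylic alcohol and capture of the delocalised cation by triphenylphosphine at the primary terminus (SN1' allylic transposition) gives the conjugated phosphonium salt, purified as the all-E isomer by crystallisation.

Step 15
Reactants: 21 C15 phosphonium bromide; 22 (2E,4E,6E)-2,7-dimethylocta-2,4,6-trienedial
Product: 24 (2E,4E,6E,8E,10E,12E,14E)-2,7,11,15,19-pentamethylicosa-2,4,6,8,10,12,14,18-octaenal, via C15 ylide 23 (not isolated)
Conditions: 22 (3 equiv), NaOMe, CH2Cl2/MeOH, 0 °C → rt; then heptane, reflux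
Reagents that add atoms: none
Why: Wittig olefination of one formyl group of the excess symmetrical dialdehyde by the allylic ylide forms C11'=C12', and the sterically strained Z isomer at this bond should isomerise to E on heating.

Step 16
Reactants: 24 C25 aldehyde
Product: 25 (2E,4E,6E,8E,10E,12E,14E)-2,7,11,15,19-pentamethylicosa-2,4,6,8,10,12,14,18-octaen-1-ol
Conditions: NaBH4, THF/MeOH, 0 °C
Reagents that add atoms: none
Why: Borohydride 1,2-reduction of the polyenal gives the primary allylic alcohol with no effect on the polyene.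

Step 17
Reactants: 25 C25 alcohol
Product: 26 [(2E,4E,6E,8E,10E,12E,14E)-2,7,11,15,19-pentamethylicosa-2,4,6,8,10,12,14,18-octaen-1-yl]triphenylphosphonium bromide
Conditions: PPh3·HBr, CH2Cl2/MeOH, 0 °C → rt, dark
Reagents that add atoms: triphenylphosphine hydrobromide, [Br-].[PH+](c1ccccc1)(c1ccccc1)c1ccccc1
Why: SN1-type substitution of the polyenyl alcohol, in which the delocalised cation is captured by triphenylphosphine at the primary terminus, follows the preparation of retinyltriphenylphosphonium salts from retinol.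

Step 18
Reactants: 18 C15 ring dienal; 26 C25 phosphonium bromide
Product: 28 triethyl{[(1S,2R,3S)-2-[(1E,3E,5E,7E,9E,11E,13E,15E,17E,19E)-3,7,12,16,20,24-hexamethylpentacosa-1,3,5,7,9,11,13,15,17,19,23-undecaen-1-yl]-1-methyl-3-(prop-1-en-2-yl)cyclopentyl]oxy}silane, via C25 ylide 27 (not isolated)
Conditions: NaOMe, CH2Cl2/MeOH, 0 °C → rt, dark, Ar; then heptane, reflux
Reagents that add atoms: none
Why: Wittig olefination between the C25 ylide and the C15 dienal forms C11=C12 in the way retinyl ylide and retinal are joined, and heating should convert the hindered 11Z isomer into the all-E polyene.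

Step 19
Reactants: 28 silyl-protected C40 polyene
Product: 29 (1S,2R,3S)-2-[(1E,3E,5E,7E,9E,11E,13E,15E,17E,19E)-3,7,12,16,20,24-hexamethylpentacosa-1,3,5,7,9,11,13,15,17,19,23-undecaen-1-yl]-1-methyl-3-(prop-1-en-2-yl)cyclopentan-1-ol (CNP0222499.1)
Conditions: Bu4NF, THF, 0 °C → rt, dark
Reagents that add atoms: none
Why: Fluoride cleavage of the tertiary triethylsilyl ether, under conditions that polyenes tolerate, frees the C5 hydroxyl and gives the target.

Compound list
1 | 2-methyl-2-vinyloxirane (racemic) | CC1(C=C)CO1 | starting material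
2 | (2E)-4-chloro-2-methylbut-2-en-1-ol | OC/C(C)=C/CCl | intermediate
3 | tert-butyl{[(2E)-4-chloro-2-methylbut-2-en-1-yl]oxy}dimethylsilane | CC(C)(C)[Si](C)(C)OC/C(C)=C/CCl | intermediate
4 | methyl acetoacetate | COC(=O)CC(C)=O | starting material
5 | sodium lithium dianion of methyl acetoacetate | C=C([O-])C=C([O-])OC.[Na+].[Li+] | intermediate
6 | methyl (6E)-8-[(tert-butyldimethylsilyl)oxy]-7-methyl-3-oxooct-6-enoate | COC(=O)CC(=O)CC/C=C(\C)CO[Si](C)(C)C(C)(C)C | intermediate
7 | methyl (6E)-8-hydroxy-7-methyl-3-oxooct-6-enoate | COC(=O)CC(=O)CC/C=C(\C)CO | intermediate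
8 | methyl (6E)-8-[(methoxycarbonyl)oxy]-7-methyl-3-oxooct-6-enoate | COC(=O)CC(=O)CC/C=C(\C)COC(=O)OC | intermediate
9 | methyl (1R,5S)-2-oxo-5-(prop-1-en-2-yl)cyclopentane-1-carboxylate | C=C(C)[C@H]1CCC(=O)[C@@H]1C(=O)OC | intermediate
10 | methyl (1R,2S,5S)-2-hydroxy-2-methyl-5-(prop-1-en-2-yl)cyclopentane-1-carboxylate | C=C(C)[C@H]1CC[C@](C)(O)[C@@H]1C(=O)OC | intermediate
11 | methyl (1R,2S,5S)-2-methyl-5-(prop-1-en-2-yl)-2-[(triethylsilyl)oxy]cyclopentane-1-carboxylate | C=C(C)[C@H]1CC[C@](C)(O[Si](CC)(CC)CC)[C@@H]1C(=O)OC | intermediate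
12 | {(1S,2S,5S)-2-methyl-5-(prop-1-en-2-yl)-2-[(triethylsilyl)oxy]cyclopentyl}methanol | C=C(C)[C@H]1CC[C@](C)(O[Si](CC)(CC)CC)[C@@H]1CO | intermediate
13 | (1R,2S,5S)-2-methyl-5-(prop-1-en-2-yl)-2-[(triethylsilyl)oxy]cyclopentane-1-carbaldehyde | C=C(C)[C@H]1CC[C@](C)(O[Si](CC)(CC)CC)[C@@H]1C=O | intermediate
14 | diethyl [(2E)-3-cyano-2-methylprop-2-en-1-yl]phosphonate | CCOP(=O)(OCC)C/C(C)=C/C#N | starting material
15 | sodium salt of the carbanion of phosphonate 14 | CCOP(=O)(OCC)[CH-]/C(C)=C/C#N.[Na+] | intermediate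
16 | (2E,4E)-3-methyl-5-{(1R,2S,5S)-2-methyl-5-(prop-1-en-2-yl)-2-[(triethylsilyl)oxy]cyclopentyl}penta-2,4-dienenitrile | C=C(C)[C@H]1CC[C@](C)(O[Si](CC)(CC)CC)[C@@H]1/C=C/C(C)=C/C#N | intermediate
17 | N-(diisobutylaluminio) aldimine of dienal 18 | C=C(C)[C@H]1CC[C@](C)(O[Si](CC)(CC)CC)[C@@H]1/C=C/C(C)=C/C=N[Al](CC(C)C)CC(C)C | intermediate
18 | (2E,4E)-3-methyl-5-{(1R,2S,5S)-2-methyl-5-(prop-1-en-2-yl)-2-[(triethylsilyl)oxy]cyclopentyl}penta-2,4-dienal | C=C(C)[C@H]1CC[C@](C)(O[Si](CC)(CC)CC)[C@@H]1/C=C/C(C)=C/C=O | intermediate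
19 | pseudoionone, (3E,5E)-6,10-dimethylundeca-3,5,9-trien-2-one | CC(=O)/C=C/C=C(\C)CCC=C(C)C | starting material
20 | (4E,6E)-3,7,11-trimethyldodeca-1,4,6,10-tetraen-3-ol (racemic) | C=CC(C)(O)/C=C/C=C(\C)CCC=C(C)C | intermediate
21 | [(2E,4E,6E)-3,7,11-trimethyldodeca-2,4,6,10-tetraen-1-yl]triphenylphosphonium bromide | [Br-].c1ccccc1[P+](c1ccccc1)(c1ccccc1)C/C=C(C)/C=C/C=C(\C)CCC=C(C)C | intermediate
22 | (2E,4E,6E)-2,7-dimethylocta-2,4,6-trienedial | O=C/C(C)=C/C=C/C=C(C)/C=O | starting material
23 | ylide of salt 21, [(2E,4E,6E)-3,7,11-trimethyldodeca-2,4,6,10-tetraen-1-ylidene]triphenylphosphorane | c1ccccc1P(c1ccccc1)(c1ccccc1)=C/C=C(C)/C=C/C=C(\C)CCC=C(C)C | intermediate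
24 | (2E,4E,6E,8E,10E,12E,14E)-2,7,11,15,19-pentamethylicosa-2,4,6,8,10,12,14,18-octaenal | O=C/C(C)=C/C=C/C=C(C)/C=C/C=C(C)/C=C/C=C(\C)CCC=C(C)C | intermediate
25 | (2E,4E,6E,8E,10E,12E,14E)-2,7,11,15,19-pentamethylicosa-2,4,6,8,10,12,14,18-octaen-1-ol | OC/C(C)=C/C=C/C=C(C)/C=C/C=C(C)/C=C/C=C(\C)CCC=C(C)C | intermediate
26 | [(2E,4E,6E,8E,10E,12E,14E)-2,7,11,15,19-pentamethylicosa-2,4,6,8,10,12,14,18-octaen-1-yl]triphenylphosphonium bromide | [Br-].c1ccccc1[P+](c1ccccc1)(c1ccccc1)C/C(C)=C/C=C/C=C(C)/C=C/C=C(C)/C=C/C=C(\C)CCC=C(C)C | intermediate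
27 | ylide of salt 26, [(2E,4E,6E,8E,10E,12E,14E)-2,7,11,15,19-pentamethylicosa-2,4,6,8,10,12,14,18-octaen-1-ylidene]triphenylphosphorane | c1ccccc1P(c1ccccc1)(c1ccccc1)=C/C(C)=C/C=C/C=C(C)/C=C/C=C(C)/C=C/C=C(\C)CCC=C(C)C | intermediate
28 | triethylsilyl ether of the target (full name in step 18) | C=C(C)[C@H]1CC[C@](C)(O[Si](CC)(CC)CC)[C@@H]1/C=C/C(C)=C/C=C/C(C)=C/C=C/C=C(C)/C=C/C=C(C)/C=C/C=C(\C)CCC=C(C)C | intermediate
29 | (1S,2R,3S)-2-[(1E,3E,5E,7E,9E,11E,13E,15E,17E,19E)-3,7,12,16,20,24-hexamethylpentacosa-1,3,5,7,9,11,13,15,17,19,23-undecaen-1-yl]-1-methyl-3-(prop-1-en-2-yl)cyclopentan-1-ol; in carotenoid numbering (2S,5S,6R) | C=C(C)[C@H]1CC[C@](C)(O)[C@@H]1/C=C/C(C)=C/C=C/C(C)=C/C=C/C=C(C)/C=C/C=C(C)/C=C/C=C(\C)CCC=C(C)C | target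

Total step count: 19. Longest linear sequence: 14 steps (steps 1–12, 18 and 19); the C25 branch (steps 13–17) is 5 steps.

Steps most likely to fail

Step 6. Each diastereomeric allyl complex may cyclise before the two can interconvert, so that the ligand cannot impose one configuration at C2; closure through oxygen or at the terminal allyl carbon are lesser concerns. The fallback gives up catalyst control for resolution through covalent diastereomers. It sets out from 8: ring closure with achiral Pd(PPh3)4 in MeCN should give the racemic trans keto ester F1. Condensation with (R)-1-phenylethylamine (toluene, 4 Å MS, cat. AcOH) gives two diastereomeric enamino esters, from which the (5R) enamino ester F2 is separated by crystallisation or chromatography. Hydrolysis with aqueous oxalic acid in THF comes back to the route at 9.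

Step 7. The Grignard reagent may deprotonate the acidic C6–H in place of adding to the carbonyl, or facial selectivity may erode because the isopropenyl group on C2 lies on the face that methyl must use. The fallback removes the 1,3-dicarbonyl character before methylation. It sets out from 9: LiAlH4 (Et2O, 0 °C) gives the diol F3 as a mixture of carbinol epimers, and pivaloyl chloride in pyridine acylates the primary hydroxyl to give the pivalate F4. Dess–Martin periodinane gives the ketone F5, now an ordinary 2-substituted cyclopentanone. MeMgBr/CeCl3 at −78 °C adds anti to the adjacent pivaloyloxymethyl group to give the tertiary alcohol F6, and Et3SiOTf with 2,6-lutidine gives the silyl ether F7. iBu2AlH then removes the pivalate and comes back to the route at 12.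

Step 17. Acid ionisation of the pentaenyl alcohol may scramble double-bond geometry, let the phosphine add at an internal carbon or oligomerise the cation. The fallback inverts the polarity of the last coupling, so that the C25 unit stays an aldehyde and no acid meets the polyene. It sets out from 18: NaBH4 gives the dienol F8. Mitsunobu reaction with 2-sulfanyl-1,3-benzothiazole (PPh3, diisopropyl azodicarboxylate) gives the sulfide F9, and (NH4)6Mo7O24 with H2O2 in EtOH at 0 °C oxidises it to the sulfone F10. Deprotonation with NaN(SiMe3)2 at −78 °C and addition of aldehyde 24 (Julia–Kocienski olefination), followed by the same thermal isomerisation, comes back to the route at 28. Steps 16 and 17 are then not needed.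

Further compounds
F1 | step 6 | racemic trans methyl 2-oxo-5-(prop-1-en-2-yl)cyclopentane-1-carboxylate (9 together with its enantiomer) | C=C(C)C1CCC(=O)C1C(=O)OC
F2 | step 6 | methyl (5R)-2-{[(1R)-1-phenylethyl]amino}-5-(prop-1-en-2-yl)cyclopent-1-ene-1-carboxylate | C=C(C)[C@H]1CCC(N[C@H](C)c2ccccc2)=C1C(=O)OC
F3 | step 7 | (2S,3S)-2-(hydroxymethyl)-3-(prop-1-en-2-yl)cyclopentan-1-ol (both C1 epimers) | C=C(C)[C@H]1CCC(O)[C@@H]1CO
F4 | step 7 | [(1S,5S)-2-hydroxy-5-(prop-1-en-2-yl)cyclopentyl]methyl 2,2-dimethylpropanoate (both C2 epimers) | C=C(C)[C@H]1CCC(O)[C@@H]1COC(=O)C(C)(C)C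
F5 | step 7 | [(1S,5S)-2-oxo-5-(prop-1-en-2-yl)cyclopentyl]methyl 2,2-dimethylpropanoate | C=C(C)[C@H]1CCC(=O)[C@@H]1COC(=O)C(C)(C)C
F6 | step 7 | [(1S,2S,5S)-2-hydroxy-2-methyl-5-(prop-1-en-2-yl)cyclopentyl]methyl 2,2-dimethylpropanoate | C=C(C)[C@H]1CC[C@](C)(O)[C@@H]1COC(=O)C(C)(C)C
F7 | step 7 | {(1S,2S,5S)-2-methyl-5-(prop-1-en-2-yl)-2-[(triethylsilyl)oxy]cyclopentyl}methyl 2,2-dimethylpropanoate | C=C(C)[C@H]1CC[C@](C)(O[Si](CC)(CC)CC)[C@@H]1COC(=O)C(C)(C)C
F8 | step 17 | (2E,4E)-3-methyl-5-{(1R,2S,5S)-2-methyl-5-(prop-1-en-2-yl)-2-[(triethylsilyl)oxy]cyclopentyl}penta-2,4-dien-1-ol | C=C(C)[C@H]1CC[C@](C)(O[Si](CC)(CC)CC)[C@@H]1/C=C/C(C)=C/CO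
F9 | step 17 | 2-{[(2E,4E)-3-methyl-5-{(1R,2S,5S)-2-methyl-5-(prop-1-en-2-yl)-2-[(triethylsilyl)oxy]cyclopentyl}penta-2,4-dien-1-yl]sulfanyl}-1,3-benzothiazole | C=C(C)[C@H]1CC[C@](C)(O[Si](CC)(CC)CC)[C@@H]1/C=C/C(C)=C/CSc1nc2ccccc2s1
F10 | step 17 | 2-{[(2E,4E)-3-methyl-5-{(1R,2S,5S)-2-methyl-5-(prop-1-en-2-yl)-2-[(triethylsilyl)oxy]cyclopentyl}penta-2,4-dien-1-yl]sulfonyl}-1,3-benzothiazole | C=C(C)[C@H]1CC[C@](C)(O[Si](CC)(CC)CC)[C@@H]1/C=C/C(C)=C/CS(=O)(=O)c1nc2ccccc2s1
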